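**Plan**

Ring labels: A = 3-methoxyphenyl; B = central phenol ring (C1 OH, C2 aryloxy, C4 arylethyl chain); C = para-phenylene of the diaryl ether; D = 3-hydroxyphenyl.
Retrosynthesis: remove the MOM group on ring D, take ring B back to a 6-aryloxycyclohex-2-enone (dehydrogenation, decarboxylation) and cut its C2–C3 and C5–C6 bonds. This is possible because C1(OH) and C2(OAr) are neighbours and the C4 chain is para to OH: C1/C2/C6 are the ketone carbon, the aryloxy-bearing carbon and the methyl of a 2-aryloxyacetoacetate, and C3/C4/C5 are the methylene, α-carbon and formyl carbon of a 2-substituted acrolein.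
Further cuts: the O–C2 bond (phenoxide plus 2-chloroacetoacetate), the C/D ethano bridge (Wittig olefination, hydrogenation) and the acrolein methylene (formaldehyde methylenation of a ring A butanal).
Forward: rings A, C and D are bought as benzene derivatives. The C/D bibenzyl phenol is made and O-alkylated, the ring A enal is made in three steps, and ring B is the only ring constructed, by Robinson annulation, then decarboxylated, aromatised and deprotected.
Stereochemistry: the target has no stereocentre. The sp3 centres created in the annulation and the decarboxylation are uncontrolled and disappear on aromatisation; the stilbene geometry is erased by hydrogenation.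

Key step: step 10

Remark on the chemistry: the keto ester carries an allyl ester, so that the activating carboxyl group can be removed with palladium and formate under neutral conditions instead of by saponification. ArO below stands for 4-{2-[3-(methoxymethoxy)phenyl]ethyl}phenoxy.

**Route**

Step 1
Reactants: 1 3-hydroxybenzaldehyde
Product: 2 3-(methoxymethoxy)benzaldehyde
Conditions: MOMCl, iPr2NEt, CH2Cl2, 0 °C → rt
Reagents that add atoms: chloromethyl methyl ether (MOMCl), COCCl
Why: Williamson-type O-alkylation of the phenol by the reactive α-chloro ether under amine base gives the MOM acetal, which masks the ring D hydroxyl through the basic, reductive and palladium-mediated steps while the aldehyde stays free for olefination.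

Step 2
Reactants: 3 4-(benzyloxy)benzyl chloride
Product: 4 [4-(benzyloxy)benzyl]triphenylphosphonium chloride
Conditions: PPh3, toluene, reflux
Reagents that add atoms: triphenylphosphine, c1ccc(cc1)P(c1ccccc1)c1ccccc1
Why: SN2 quaternisation of triphenylphosphine by the activated benzylic chloride gives the Wittig salt, and the benzyl ether is inert under these neutral conditions.

Step 3
Reactants: 4 [4-(benzyloxy)benzyl]triphenylphosphonium chloride, 2 3-(methoxymethoxy)benzaldehyde
Product: 6 1-(benzyloxy)-4-{2-[3-(methoxymethoxy)phenyl]ethenyl}benzene (E/Z mixture), via phosphonium ylide 5 (not isolated)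
Conditions: KOtBu, THF, 0 °C; then 2, 0 °C → rt
Reagents that add atoms: none
Why: Wittig olefination of the semi-stabilised benzylic ylide with the aromatic aldehyde joins the two carbons of the future ethano bridge between rings C and D, and the alkene geometry is irrelevant because the double bond is hydrogenated in the next step.

Step 4
Reactants: 6 1-(benzyloxy)-4-{2-[3-(methoxymethoxy)phenyl]ethenyl}benzene
Product: 7 4-{2-[3-(methoxymethoxy)phenyl]ethyl}phenol
Conditions: H2 (1 atm), 10% Pd/C, EtOAc–EtOH, rt
Reagents that add atoms: none
Why: Heterogeneous catalytic hydrogenation saturates the stilbene double bond and hydrogenolyses the benzyl ether in the same operation, while the MOM acetal and the arenes are untouched under neutral conditions, so that only the ring C hydroxyl is set free.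

Step 5
Reactants: 8 allyl acetoacetate (prop-2-en-1-yl 3-oxobutanoate)
Product: 9 allyl 2-chloro-3-oxobutanoate (racemic)
Conditions: SO2Cl2 (1.0 equiv), CH2Cl2, 0 °C → rt
Reagents that add atoms: sulfuryl chloride, O=S(=O)(Cl)Cl
Why: Electrophilic α-chlorination of the enol of the β-keto ester by sulfuryl chloride is fast and ionic at 0 °C, so that one equivalent should give the racemic monochloride without touching the allyl double bond.

Step 6
Reactants: 7 4-{2-[3-(methoxymethoxy)phenyl]ethyl}phenol, 9 allyl 2-chloro-3-oxobutanoate
Product: 10 allyl 2-(ArO)-3-oxobutanoate (racemic)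
Conditions: K2CO3, acetone, reflux
Reagents that add atoms: none
Why: Williamson ether synthesis by SN2 displacement of the chloride flanked by two carbonyl groups with the potassium phenoxide of 7, the usual entry to 2-aryloxyacetoacetates, forms the O–C2 bond of ring B and gives a racemic, readily enolised keto ester.

Step 7
Reactants: 11 4-(3-methoxyphenyl)butanoic acid
Product: 12 4-(3-methoxyphenyl)butan-1-ol
Conditions: BH3·THF, THF, 0 °C → rt; aqueous work-up
Reagents that add atoms: none
Why: Borane reduction of a carboxylic acid proceeds chemoselectively through an acyloxyborane to the primary alcohol, and the anisole ring is inert.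

Step 8
Reactants: 12 4-(3-methoxyphenyl)butan-1-ol
Product: 13 4-(3-methoxyphenyl)butanal
Conditions: PhI(OAc)2, TEMPO (10 mol %), CH2Cl2, rt
Reagents that add atoms: none
Why: The TEMPO/PhI(OAc)2 oxoammonium oxidation converts the primary alcohol into the aldehyde without over-oxidation to the acid and without attack on the electron-rich arene.

Step 9
Reactants: 13 4-(3-methoxyphenyl)butanal
Product: 14 4-(3-methoxyphenyl)-2-methylidenebutanal
Conditions: 37% aq. CH2O, pyrrolidine (10 mol %), EtCO2H (10 mol %), iPrOH, 45 °C
Reagents that add atoms: formaldehyde, C=O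
Why: Amine/acid-catalysed Mannich-type α-methylenation (enamine addition to formaldehyde, then elimination of the amine) installs the methylidene carbon that becomes C3 of ring B, under buffered conditions mild enough to keep the polymerisation-prone enal intact for immediate use.

Step 10
Reactants: 10 allyl 2-(ArO)-3-oxobutanoate, 14 4-(3-methoxyphenyl)-2-methylidenebutanal
Product: 17 allyl 1-(ArO)-5-[2-(3-methoxyphenyl)ethyl]-2-oxocyclohex-3-ene-1-carboxylate (diastereomer mixture), via keto aldehyde 15 (not isolated), via ketol 16 (not isolated)
Conditions: Et3N (0.2 equiv), toluene, 0 °C → rt; then pyrrolidine (0.3 equiv), AcOH (0.3 equiv), 4 Å MS, 60 °C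
Reagents that add atoms: none
Why: Triethylamine generates the enolate of 10 at the carbon between its two carbonyl groups (C2 of ring B), which adds in a Michael reaction to the methylene terminus of enal 14 to give keto aldehyde 15; hydroxide and alkoxide bases are avoided so that the non-enolisable adduct is not cleaved by retro-Claisen attack. Pyrrolidinium acetate then promotes the intramolecular aldol addition of the acetyl methyl group to the formyl group (ketol 16) and the E1cB loss of water, so that the C2–C3 and C5–C6 bonds of ring B are both formed in one flask. The closest known reaction type is the Robinson annulation of 2-substituted acetoacetates with acroleins to 6,6-disubstituted cyclohex-2-enones. Ring B closes in a 6-(enolendo)-exo-trig aldol. The quaternary C2 and the chain-bearing C4 of ring B are formed without control as a diastereomer mixture, which is acceptable because both become sp2 on aromatisation. The step needs C–C bond formation only at the doubly activated carbon and closure only to the six-membered ring; the first is secured because that carbon is the only position acidic enough for amine catalysis, the second because the only other aldol available (aldehyde α-carbon onto the ketone) would give a cyclobutane.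

Step 11
Reactants: 17 allyl 1-(ArO)-5-[2-(3-methoxyphenyl)ethyl]-2-oxocyclohex-3-ene-1-carboxylate
Product: 19 6-(ArO)-4-[2-(3-methoxyphenyl)ethyl]cyclohex-2-en-1-one (diastereomer mixture), via keto acid 18 (not isolated)
Conditions: Pd(OAc)2 (5 mol %), PPh3 (10 mol %), HCO2H, Et3N, THF, rt
Reagents that add atoms: none
Why: Zerovalent palladium formed in situ ionises the allyl ester, formate reduces the allyl group to propene (Tsuji–Trost-type deallylation with formate as hydride donor) and the freed β-keto acid loses CO2 at room temperature, which removes the activating group without the retro-Claisen cleavage that hydroxide could cause; the new stereocentre at C2 of ring B is uncontrolled and is erased in the next step.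

Step 12
Reactants: 19 6-(ArO)-4-[2-(3-methoxyphenyl)ethyl]cyclohex-2-en-1-one
Product: 21 2-(ArO)-4-[2-(3-methoxyphenyl)ethyl]phenol, via dienone 20 (not isolated)
Conditions: Pd(O2CCF3)2 (5 mol %), 2-(dimethylamino)pyridine (10 mol %), TsOH·H2O (20 mol %), O2 (1 atm), DMSO, 80 °C
Reagents that add atoms: none
Why: Palladium-catalysed aerobic dehydrogenation of a cyclohexenone to a phenol, in which a divalent palladium enolate undergoes β-hydride elimination across C2–C3 of ring B to dienone 20 that tautomerises to the arene while O2 reoxidises the zerovalent palladium, is preferred to quinone oxidants because those could dehydrogenate the 4-alkylphenol product further at its benzylic position; both remaining stereocentres vanish here.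

Step 13
Reactants: 21 2-(ArO)-4-[2-(3-methoxyphenyl)ethyl]phenol
Product: 22 2-{4-[2-(3-hydroxyphenyl)ethyl]phenoxy}-4-[2-(3-methoxyphenyl)ethyl]phenol (target)
Conditions: 3 M HCl in MeOH, 40 °C
Reagents that add atoms: none
Why: Acid-catalysed acetal exchange with methanol cleaves the MOM ether of ring D and traps the methoxymethyl cation as dimethoxymethane, while the methyl ether, the diaryl ether and both phenols are stable.

**Compound list**

1 | 3-hydroxybenzaldehyde | O=Cc1cccc(O)c1 | starting material
2 | 3-(methoxymethoxy)benzaldehyde | COCOc1cccc(C=O)c1 | intermediate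
3 | 4-(benzyloxy)benzyl chloride [1-(benzyloxy)-4-(chloromethyl)benzene] | ClCc1ccc(OCc2ccccc2)cc1 | starting material
4 | [4-(benzyloxy)benzyl]triphenylphosphonium chloride | [Cl-].c1ccc(COc2ccc(C[P+](c3ccccc3)(c3ccccc3)c3ccccc3)cc2)cc1 | intermediate
5 | [4-(benzyloxy)benzylidene]triphenylphosphorane (ylide, formed in the flask, not isolated) | c1ccc(COc2ccc(C=P(c3ccccc3)(c3ccccc3)c3ccccc3)cc2)cc1 | intermediate
6 | 1-(benzyloxy)-4-{2-[3-(methoxymethoxy)phenyl]ethenyl}benzene (E/Z mixture) | COCOc1cccc(C=Cc2ccc(OCc3ccccc3)cc2)c1 | intermediate
7 | 4-{2-[3-(methoxymethoxy)phenyl]ethyl}phenol | COCOc1cccc(CCc2ccc(O)cc2)c1 | intermediate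
8 | allyl acetoacetate (prop-2-en-1-yl 3-oxobutanoate) | C=CCOC(=O)CC(C)=O | starting material
9 | allyl 2-chloro-3-oxobutanoate (racemic) | C=CCOC(=O)C(Cl)C(C)=O | intermediate
10 | allyl 2-(4-{2-[3-(methoxymethoxy)phenyl]ethyl}phenoxy)-3-oxobutanoate (racemic) | C=CCOC(=O)C(Oc1ccc(CCc2cccc(OCOC)c2)cc1)C(C)=O | intermediate
11 | 4-(3-methoxyphenyl)butanoic acid | COc1cccc(CCCC(=O)O)c1 | starting material
12 | 4-(3-methoxyphenyl)butan-1-ol | COc1cccc(CCCCO)c1 | intermediate
13 | 4-(3-methoxyphenyl)butanal | COc1cccc(CCCC=O)c1 | intermediate
14 | 4-(3-methoxyphenyl)-2-methylidenebutanal | COc1cccc(CCC(=C)C=O)c1 | intermediate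
15 | allyl 2-acetyl-4-formyl-6-(3-methoxyphenyl)-2-(4-{2-[3-(methoxymethoxy)phenyl]ethyl}phenoxy)hexanoate (diastereomer mixture; formed in the flask, not isolated) | C=CCOC(=O)C(Oc1ccc(CCc2cccc(OCOC)c2)cc1)(C(C)=O)CC(C=O)CCc1cccc(OC)c1 | intermediate
16 | allyl 4-hydroxy-5-[2-(3-methoxyphenyl)ethyl]-1-(4-{2-[3-(methoxymethoxy)phenyl]ethyl}phenoxy)-2-oxocyclohexane-1-carboxylate (diastereomer mixture; formed in the flask, not isolated) | C=CCOC(=O)C1(Oc2ccc(CCc3cccc(OCOC)c3)cc2)CC(CCc2cccc(OC)c2)C(O)CC1=O | intermediate
17 | allyl 5-[2-(3-methoxyphenyl)ethyl]-1-(4-{2-[3-(methoxymethoxy)phenyl]ethyl}phenoxy)-2-oxocyclohex-3-ene-1-carboxylate (diastereomer mixture) | C=CCOC(=O)C1(Oc2ccc(CCc3cccc(OCOC)c3)cc2)CC(CCc2cccc(OC)c2)C=CC1=O | intermediate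
18 | 5-[2-(3-methoxyphenyl)ethyl]-1-(4-{2-[3-(methoxymethoxy)phenyl]ethyl}phenoxy)-2-oxocyclohex-3-ene-1-carboxylic acid (diastereomer mixture; formed in the flask, not isolated) | OC(=O)C1(Oc2ccc(CCc3cccc(OCOC)c3)cc2)CC(CCc2cccc(OC)c2)C=CC1=O | intermediate
19 | 4-[2-(3-methoxyphenyl)ethyl]-6-(4-{2-[3-(methoxymethoxy)phenyl]ethyl}phenoxy)cyclohex-2-en-1-one (diastereomer mixture) | O=C1C=CC(CCc2cccc(OC)c2)CC1Oc1ccc(CCc2cccc(OCOC)c2)cc1 | intermediate
20 | 4-[2-(3-methoxyphenyl)ethyl]-2-(4-{2-[3-(methoxymethoxy)phenyl]ethyl}phenoxy)cyclohexa-2,5-dien-1-one (formed in the flask, not isolated) | O=C1C=CC(CCc2cccc(OC)c2)C=C1Oc1ccc(CCc2cccc(OCOC)c2)cc1 | intermediate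
21 | 4-[2-(3-methoxyphenyl)ethyl]-2-(4-{2-[3-(methoxymethoxy)phenyl]ethyl}phenoxy)phenol | COCOc1cccc(CCc2ccc(Oc3cc(CCc4cccc(OC)c4)ccc3O)cc2)c1 | intermediate
22 | 2-{4-[2-(3-hydroxyphenyl)ethyl]phenoxy}-4-[2-(3-methoxyphenyl)ethyl]phenol (CNP0225725.0) | COc1cccc(CCc2ccc(O)c(Oc3ccc(CCc4cccc(O)c4)cc3)c2)c1 | target

**Step count**

Total: 13 steps.
Longest linear sequence: 8 steps (1 → 2 → 6 → 7 → 10 → 17 → 19 → 21 → 22; the same length from 3 through step 2).

**Steps most likely to fail**

Step 10 (key annulation). The conjugate addition of the hindered tertiary carbon of 10 may be slow, the enal may be consumed by self-condensation or polymerisation, and the amine may strip the acetyl group from the adduct by retro-Claisen cleavage. The fallback gives up the ester activating group in favour of enamine activation and keeps the same two ring bonds. It sets out from phenol 7, which would be alkylated with chloroacetone (K2CO3, KI cat., acetone) to 1-(4-{2-[3-(methoxymethoxy)phenyl]ethyl}phenoxy)propan-2-one F1. Its pyrrolidine enamine is expected to form toward the oxygen-bearing carbon, as α-oxygenated acetones do in enamine chemistry. Stork enamine Michael addition to enal 14 (MeCN, rt, then aqueous AcOH) should give 2-[2-(3-methoxyphenyl)ethyl]-4-(4-{2-[3-(methoxymethoxy)phenyl]ethyl}phenoxy)-5-oxohexanal F2. Aldol condensation of F2 (pyrrolidine, AcOH, toluene, 60 °C) closes the C5–C6 bond and gives cyclohexenone 19 directly. Steps 10 and 11 are bypassed and the route is rejoined at 19.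

Step 12 (aerobic dehydrogenation). The catalyst may be lost as palladium metal before conversion is complete, the electron-rich phenol product may be oxidised further, and the acid additive may remove part of the MOM group early (harmless, since it is removed next). The fallback replaces the direct C–H dehydrogenation by regiodefined enolisation and oxidation. From 19, kinetic deprotonation at the aryloxy-bearing carbon (LiN(iPr)2, THF, −78 °C) and silylation (Me3SiCl) should give trimethyl({4-[2-(3-methoxyphenyl)ethyl]-2-(4-{2-[3-(methoxymethoxy)phenyl]ethyl}phenoxy)cyclohexa-1,5-dien-1-yl}oxy)silane F3. Saegusa–Ito oxidation of F3 (Pd(OAc)2, MeCN, rt) gives dienone 20, which tautomerises, so the route is rejoined at 21.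

Step 6 (O-alkylation). Displacement at the secondary α-chloro carbon may be slow, chlorine may be transferred to the phenoxide instead, and the product may be deacetylated by base. The fallback builds the keto ester from an aryloxyacetate. From 7, alkylation with allyl bromoacetate (K2CO3, acetone) should give allyl 2-(4-{2-[3-(methoxymethoxy)phenyl]ethyl}phenoxy)acetate F4. Its lithium enolate (LiN(SiMe3)2, THF, −78 °C) would be added to acetaldehyde to give allyl 3-hydroxy-2-(4-{2-[3-(methoxymethoxy)phenyl]ethyl}phenoxy)butanoate F5 (diastereomer mixture). Oxidation with Dess–Martin periodinane (CH2Cl2, rt) returns to the route at 10.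

**Further compounds**

F1 | step 10 | 1-(4-{2-[3-(methoxymethoxy)phenyl]ethyl}phenoxy)propan-2-one | CC(=O)COc1ccc(CCc2cccc(OCOC)c2)cc1
F2 | step 10 | 2-[2-(3-methoxyphenyl)ethyl]-4-(4-{2-[3-(methoxymethoxy)phenyl]ethyl}phenoxy)-5-oxohexanal (diastereomer mixture) | O=CC(CCc1cccc(OC)c1)CC(Oc1ccc(CCc2cccc(OCOC)c2)cc1)C(C)=O
F3 | step 12 | trimethyl({4-[2-(3-methoxyphenyl)ethyl]-2-(4-{2-[3-(methoxymethoxy)phenyl]ethyl}phenoxy)cyclohexa-1,5-dien-1-yl}oxy)silane (racemic) | C[Si](C)(C)OC1=C(Oc2ccc(CCc3cccc(OCOC)c3)cc2)CC(CCc2cccc(OC)c2)C=C1
F4 | step 6 | allyl 2-(4-{2-[3-(methoxymethoxy)phenyl]ethyl}phenoxy)acetate | C=CCOC(=O)COc1ccc(CCc2cccc(OCOC)c2)cc1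
F5 | step 6 | allyl 3-hydroxy-2-(4-{2-[3-(methoxymethoxy)phenyl]ethyl}phenoxy)butanoate (diastereomer mixture) | C=CCOC(=O)C(Oc1ccc(CCc2cccc(OCOC)c2)cc1)C(C)O
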